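| flask | starting material | reagent | second substrate | third substrate | temperature | remark | time |
|---|---|---|---|---|---|---|---|
| theta | 0.10 M | 2 equiv | 0.50 equiv | 1 equiv | 60 °C | run made earlier |  |
| zeta | 0.10 M | 2 equiv | 2 equiv | 1 equiv | 82 °C | run made earlier |  |
| epsilon | 0.10 M | 2 equiv | 1 equiv | 0.50 equiv | 60 °C | run made earlier |  |
| west | 0.10 M | 2.00 equiv | 1.00 equiv | 1.00 equiv | 50 °C |  | 5.0 min |
| south-east | 0.10 M | 2.00 equiv | 1.00 equiv | 1.00 equiv | 70 °C |  | 5.0 min |
| south | 0.10 M | 2.00 equiv | 1.00 equiv | 1.00 equiv | 90 °C |  | 5.0 min |

| run | time / s | target / % | starting material / % |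
|---|---|---|---|
| theta | 10.0 | 10.0 | 89.9 |
| theta | 30.0 | 21.2 | 76.9 |
| theta | 50.0 | 30.7 | 69.5 |
| theta | 80.0 | 41.0 | 59.4 |
| theta | 120 | 48.8 | 50.0 |
| zeta | 10.0 | 21.8 | 79.0 |
| zeta | 15.0 | 25.1 | 74.7 |
| zeta | 25.0 | 28.9 | 70.7 |
| zeta | 40.0 | 35.8 | 64.8 |
| epsilon | 10.0 | 10.1 | 91.9 |
| epsilon | 15.0 | 12.9 | 86.6 |
| epsilon | 30.0 | 22.7 | 79.9 |
| epsilon | 60.0 | 34.1 | 64.0 |
| epsilon | 120 | 48.5 | 51.7 |

(scatter of a reading: 1 percentage point)

- the flask that comes out highest in amount of target, in percent of the starting material charged, or "all alike" when all lie within 1.5 percentage points (west / south-east / south / all alike)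
- target at the end, in percent of the starting material charged, west
- target at the end, in percent of the starting material charged, south-east
- target at the end, in percent of the starting material charged, south



1. The theta and epsilon runs overlap: at 120 s they read 48.8% and 48.5% of target, though a different substrate is cut in each. I suppose that the second and third substrates each use up reagent, one for one, beside the starting material.
2. That gives me a measure: the cover, the equivalents of reagent over the equivalents of all substrates, starting material included. Theta has 0.800 and epsilon 0.800.
3. The new flasks have a cover of 0.667, less than 1, so the reagent is the limiting reagent. If the substrates share equally, target stops near 66.7%.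
4. Now the pace. I allow a factor 2 in rate from 60 °C to 50 °C, so west at 300 s resembles theta at 150 s. That lies a little past the last reading at 120 s, so I commit to a little above the 48.8% read there for west.
5. With the same factor, south-east resembles theta at 600 s, well past that reading. So I put south-east and south near the stop, ahead of west, and I can't part those two.

The forecast differs. It reads the slowing as “an active species dying” and puts west highest: west 63% (52% to 76%), south-east 50% (41% to 63%), south 31% (23% to 44%).

The flasks give west 49.2%, south-east 56.6%, south 53.2%, so south-east is highest.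

    starting material + reagent → target (k = 0.0940 M⁻¹ s⁻¹, Ea = 60.0 kJ mol⁻¹)
    second substrate + reagent → second product (k = 0.160 M⁻¹ s⁻¹, Ea = 72.0 kJ mol⁻¹)
    third substrate + reagent → third product (k = 0.120 M⁻¹ s⁻¹, Ea = 66.0 kJ mol⁻¹)
    (constants at 70 °C)

My weak link was the equal share: in south-east target took 28.6% of the spent reagent, not 33.3%. At 5.00 min south-east keeps 0.940% of its reagent, and the half-life of starting material by the target step is 65 min, far longer than the 5.0 min allowed. The neighbour of south-east charged with 8.00 equiv of reagent has a cover of 2.67 and gives >99.9% of target. Its cover leaves 62.5% of the reagent, and 63% stands there.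

The readings were computed from invented constants.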